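**Retrosynthetic overview**
- The plan rests on the two vicinal phenolic oxygens on C2 and C3 of the benzoate ring (ortho and meta to the ester carbon C1). These are the two positions that a toluene-type arene dioxygenase oxidises on a monosubstituted benzene.
- C2–O and C3–O are disconnected to allyl benzoate and O2 (dioxygenase plus dihydrodiol dehydrogenase in whole cells). No ring is formed anywhere: the single benzene ring is bought, dearomatised and rearomatised in the key step.
- The chain is disconnected at C2'–C3' of the ester alkyl group (alkene cross-metathesis, then hydrogenation), giving the allyl ester handle and (S)-19-methylhenicos-1-ene.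
- The C22 alkene comes from (S)-1-bromo-2-methylbutane, 1,6-dibromohexane and 11-bromoundec-1-ene by two Li2CuCl4-catalysed Grignard couplings; the stereocentre is bought and never touched.
- The catechol is carried as its bis-TBS ether from step 2 to step 7.

Key step: step 1

Assumption: the recombinant E. coli strain co-expressing toluene dioxygenase (todC1C2BA) and cis-dihydrodiol dehydrogenase (todD) is at hand as grown, induced cells, and its cultivation is not counted as a chemical step.

**Step 1**
Reactants: 1 allyl benzoate
Product: 3 allyl 2,3-dihydroxybenzoate, via cis-dihydrodiol 2 (not isolated)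
Conditions: E. coli JM109(pDTG602) whole cells (toluene dioxygenase + cis-dihydrodiol dehydrogenase, IPTG-induced), air sparge, glucose feed, phosphate-buffered mineral medium pH 6.8, 30 °C, 1 fed in portions, polystyrene adsorbent resin; EtOAc extraction under N2, SiO2
Reagents that add atoms: dioxygen, O=O
Why: This is a Rieske arene dioxygenase cis-dihydroxylation followed by NAD+-dependent dihydrodiol dehydrogenation: the mononuclear non-haem iron site (divalent iron, supplied with electrons from NADH through reductase, ferredoxin and the [2Fe-2S] cluster) binds O2 and adds both oxygen atoms to one face of the C2=C3 bond of 1, giving the cis-(5S,6R)-dihydrodiol 2. The dehydrogenase then passes a hydride from one carbinol carbon to NAD+ and removes a proton from the other, so the ring rearomatises to catechol 3 and the NADH used in the first half-reaction is regenerated. The closest known reactions are the whole-cell toluene dioxygenase oxidation of methyl, ethyl and allyl benzoate to their 2,3-cis-diols and the two-enzyme whole-cell conversion of halo- and alkylbenzenes into 3-substituted catechols; dehydrogenation of this particular ester diol rests on that analogy. No ring closes and no stereocentre survives, because both carbinol centres of 2 become sp2 carbons of 3. The step needs 2,3- over 3,4- or ipso-1,2-regioselectivity, which the active-site binding of a monosubstituted arene secures, and ring over allyl-alkene oxidation, which the preference of the enzyme for the arene of short benzoate esters secures. The product should accumulate because the host has no catechol ring-cleaving dioxygenase, and the resin keeps its free concentration below the level that poisons the cells.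

**Step 2**
Reactants: 3 allyl 2,3-dihydroxybenzoate
Product: 4 allyl 2,3-bis[(tert-butyldimethylsilyl)oxy]benzoate
Conditions: TBSCl (3 equiv), imidazole (6 equiv), DMF, 0 → 40 °C
Reagents that add atoms: tert-butyldimethylsilyl chloride, CC(C)(C)[Si](C)(C)Cl
Why: Imidazole-promoted O-silylation of both phenols; the hydrogen-bonded C2 phenol reacts more slowly, hence the excess of reagent and the mild heating.

**Step 3**
Reactants: 5 (S)-1-bromo-2-methylbutane; 6 1,6-dibromohexane
Product: 8 (S)-1-bromo-8-methyldecane, via (S)-2-methylbutylmagnesium bromide 7 (not isolated)
Conditions: 5, Mg, THF, 40 °C; then added slowly to 6 (4 equiv), Li2CuCl4 (3 mol %), THF, −10 → 20 °C; SiO2 (hexanes) to remove excess 6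
Reagents that add atoms: none
Why: Kochi-type copper-catalysed sp3–sp3 coupling of a primary Grignard reagent with a primary bromide; the excess of 6 holds the reaction at mono-substitution, and the stereocentre, β to magnesium, takes no part and keeps its S configuration.

**Step 4**
Reactants: 8 (S)-1-bromo-8-methyldecane; 9 11-bromoundec-1-ene
Product: 11 (S)-19-methylhenicos-1-ene, via (S)-8-methyldecylmagnesium bromide 10 (not isolated)
Conditions: 8, Mg, THF, 45 °C; then 9 (0.85 equiv), Li2CuCl4 (3 mol %), THF, −10 → 20 °C; SiO2 plug (hexanes), volatiles removed in vacuo
Reagents that add atoms: none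
Why: A second Kochi-type Grignard–bromide coupling; the slight excess of 10 consumes the bromoalkene, so the only by-products are saturated hydrocarbons, which are inert in step 5 and are separated there by polarity.

**Step 5**
Reactants: 4 allyl 2,3-bis[(tert-butyldimethylsilyl)oxy]benzoate; 11 (S)-19-methylhenicos-1-ene
Product: 12 (2E,20S)-20-methyldocos-2-en-1-yl 2,3-bis[(tert-butyldimethylsilyl)oxy]benzoate (mainly E; any Z isomer is carried on)
Conditions: 4 (2 equiv), second-generation Grubbs catalyst RuCl2(=CHPh)(PCy3)(H2IMes) (5 mol %), 1,4-benzoquinone (10 mol %), CH2Cl2, 40 °C, Ar sweep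
Reagents that add atoms: none
Why: Olefin cross-metathesis of two unhindered terminal alkenes by the Chauvin [2+2]/retro-[2+2] cycle with loss of ethene; homodimers re-enter the cycle, the excess of 4 drives 11 to the cross product, and benzoquinone suppresses ruthenium-hydride double-bond migration.

**Step 6**
Reactants: 12 (2E,20S)-20-methyldocos-2-en-1-yl 2,3-bis[(tert-butyldimethylsilyl)oxy]benzoate
Product: 13 (20S)-20-methyldocosyl 2,3-bis[(tert-butyldimethylsilyl)oxy]benzoate
Conditions: H2 (1–3 atm), RhCl(PPh3)3 (5 mol %), toluene/EtOH 1:1, 25 °C
Reagents that add atoms: none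
Why: Homogeneous hydrogenation of the 1,2-disubstituted alkene by RhCl(PPh3)3, which, unlike palladium on carbon, should not hydrogenolyse the allylic C–O bond; the ester, the aryl silyl ethers and the remote stereocentre are untouched.

**Step 7**
Reactants: 13 (20S)-20-methyldocosyl 2,3-bis[(tert-butyldimethylsilyl)oxy]benzoate
Product: 14 Gentiside B, (20S)-20-methyldocosyl 2,3-dihydroxybenzoate
Conditions: TBAF (2.5 equiv), AcOH (3 equiv), THF, 0 °C, Ar
Reagents that add atoms: none
Why: Fluoride cleavage of both aryl silyl ethers, driven by the Si–F bond; acetic acid protonates the phenoxides as they form, so the catechol is not exposed to base and air and the ester is not attacked.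

**Compound list**
1 | allyl benzoate (prop-2-en-1-yl benzoate) | C=CCOC(=O)c1ccccc1 | starting material
2 | allyl (5S,6R)-5,6-dihydroxycyclohexa-1,3-diene-1-carboxylate (cis-2,3-dihydrodiol) | C=CCOC(=O)C1=CC=C[C@H](O)[C@@H]1O | intermediate (not isolated)
3 | allyl 2,3-dihydroxybenzoate | C=CCOC(=O)c1cccc(O)c1O | intermediate
4 | allyl 2,3-bis[(tert-butyldimethylsilyl)oxy]benzoate | C=CCOC(=O)c1cccc(O[Si](C)(C)C(C)(C)C)c1O[Si](C)(C)C(C)(C)C | intermediate
5 | (S)-1-bromo-2-methylbutane | CC[C@H](C)CBr | starting material
6 | 1,6-dibromohexane | BrCCCCCCBr | starting material
7 | (S)-2-methylbutylmagnesium bromide | CC[C@H](C)C[Mg]Br | intermediate (not isolated)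
8 | (S)-1-bromo-8-methyldecane | CC[C@H](C)CCCCCCCBr | intermediate
9 | 11-bromoundec-1-ene | C=CCCCCCCCCCBr | starting material
10 | (S)-8-methyldecylmagnesium bromide | CC[C@H](C)CCCCCCC[Mg]Br | intermediate (not isolated)
11 | (S)-19-methylhenicos-1-ene | CC[C@H](C)CCCCCCCCCCCCCCCCC=C | intermediate
12 | (2E,20S)-20-methyldocos-2-en-1-yl 2,3-bis[(tert-butyldimethylsilyl)oxy]benzoate | CC[C@H](C)CCCCCCCCCCCCCCCC/C=C/COC(=O)c1cccc(O[Si](C)(C)C(C)(C)C)c1O[Si](C)(C)C(C)(C)C | intermediate
13 | (20S)-20-methyldocosyl 2,3-bis[(tert-butyldimethylsilyl)oxy]benzoate | CC[C@H](C)CCCCCCCCCCCCCCCCCCCOC(=O)c1cccc(O[Si](C)(C)C(C)(C)C)c1O[Si](C)(C)C(C)(C)C | intermediate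
14 | Gentiside B, (20S)-20-methyldocosyl 2,3-dihydroxybenzoate | CC[C@H](C)CCCCCCCCCCCCCCCCCCCOC(=O)c1cccc(O)c1O | target

**Totals**
Total step count: 7. Longest linear sequence: 5 steps (steps 3, 4, 5, 6, 7 from bromide 5; equally steps 1, 2, 5, 6, 7 from allyl benzoate 1).

**Steps most likely to fail**

1. Step 1. The dehydrogenase may turn over the ester-bearing diol too slowly, so that the oxidation stops at the diol, or the catechol may poison the cells and autoxidise before it is adsorbed, so that the biotransformation stalls. The fallback abandons the enzymatic oxidation, takes the catechol ring from purchased 2,3-dihydroxybenzoic acid and builds the whole C23 chain first. It sets out from bromide 8 and comes back at target 14. Bromide 8 is converted into Grignard reagent 10 (Mg, THF) and coupled with excess 1,12-dibromododecane (4 equiv, Li2CuCl4 3 mol %, THF, −10 → 20 °C) to give (S)-1-bromo-20-methyldocosane F1. Alkylation of the carboxylate of 2,3-dihydroxybenzoic acid with this bromide (KHCO3, DMF/THF, 60 °C) should then give 14 directly, because hydrogencarbonate deprotonates only the carboxylic acid and leaves both phenols protonated.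

2. Step 5. Statistical homodimerisation may consume the partners, and ruthenium-hydride double-bond migration before metathesis would produce chain-shortened homologues that cannot be separated from the C23 ester. The fallback replaces metathesis by an alkyl–alkyl Suzuki–Miyaura coupling across the same allyl handle. It sets out from bromide 8 and allyl ester 4 and comes back at saturated ester 13, so step 6 is no longer needed. Grignard reagent 10 from 8 is coupled with excess 1,9-dibromononane (Li2CuCl4, THF) to give (S)-1-bromo-17-methylnonadecane F2. Ester 4 is hydroborated at the terminal carbon with 9-BBN-H (THF, 0 → 25 °C) to give 3-(9-borabicyclo[3.3.1]nonan-9-yl)propyl 2,3-bis[(tert-butyldimethylsilyl)oxy]benzoate F3, used in solution. The two are then joined with Pd(OAc)2 (4 mol %), PCy3 (8 mol %) and K3PO4·H2O in THF at 25 °C to give 13. Any partial loss of an aryl silyl group to the phosphate base is harmless, since step 7 removes both.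

3. Step 3. The Grignard reagent may alkylate both ends of the symmetrical dibromide, and the excess dibromide, close in volatility to the product, may not be removed completely, which would carry a difunctional electrophile into step 4. The fallback uses a C6 electrophile whose two ends are differentiated. It sets out from bromide 5 and comes back at bromide 8. Grignard reagent 7 from 5 is coupled with purchased 2-(6-bromohexyloxy)oxane (Li2CuCl4 3 mol %, THF, −10 → 20 °C) to give 2-{[(8S)-8-methyldecyl]oxy}oxane F4, a mixture of acetal epimers. Acetal exchange (TsOH cat., MeOH, 25 °C) gives (S)-8-methyldecan-1-ol F5, and an Appel reaction (CBr4, PPh3, CH2Cl2, 0 °C) gives 8.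

**Further compounds**
F1 | step 1 | (S)-1-bromo-20-methyldocosane | CC[C@H](C)CCCCCCCCCCCCCCCCCCCBr
F2 | step 5 | (S)-1-bromo-17-methylnonadecane | CC[C@H](C)CCCCCCCCCCCCCCCCBr
F3 | step 5 | 3-(9-borabicyclo[3.3.1]nonan-9-yl)propyl 2,3-bis[(tert-butyldimethylsilyl)oxy]benzoate | CC(C)(C)[Si](C)(C)Oc1cccc(C(=O)OCCCB2C3CCCC2CCC3)c1O[Si](C)(C)C(C)(C)C
F4 | step 3 | 2-{[(8S)-8-methyldecyl]oxy}oxane (acetal carbon unassigned, both epimers) | CC[C@H](C)CCCCCCCOC1CCCCO1
F5 | step 3 | (S)-8-methyldecan-1-ol | CC[C@H](C)CCCCCCCO
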